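**Retrosynthetic overview**

1. Target 22 ⇒ seco-diene 21: ring-closing metathesis at C4=C5 closes the ten-membered carbocycle last.
2. 21 ⇒ carbinol 18: the C8–O isobutyrate is made by a stereoinvertive Mitsunobu C–O bond formation; 18 ⇒ aldehyde 8 + bromobutenolide 16 by zinc Barbier allylation (C7–C8), with C6 relaying to C7 and C8.
3. 16 ⇒ dienol 12 + acid 13: lactone C–O bond by esterification, butenolide (first ring) by metathesis; 12 ⇒ sorbyl carbonate 10 by the key step, a new Ir-catalysed enantioselective allylic C–O substitution that creates the C6–O stereocentre.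
4. 8 ⇒ geraniol 1: C10–O from Sharpless epoxidation/Red-Al opening, C3–O from Shi epoxidation/silyl-triflate epoxide isomerisation.
5. Ring order: γ-lactone (as butenolide 16) first, ten-membered carbocycle last.

Germacrane numbering (C1–C15) is used for positions in the target.

Assumption 1: the zinc Barbier addition (step 11) follows the chair transition state of related bromolactone allylations and gives the 7,8-anti (8S) carbinol, so C8 is inverted in step 12.

Assumption 2: the (Sa,Sc,Sc) phosphoramidite gives the 3S alcohol in step 8 (by analogy with simple allyl carbonates); the mirror-image ligand is used if the opposite sense is found.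

**Route**

Step 1
Reactants: 1 geraniol
Product: 2 (2S,3S)-2,3-epoxygeraniol
Conditions: Ti(OiPr)4 (5 mol%), L-(+)-DET (7 mol%), t-BuOOH, 4 Å MS, CH2Cl2, −20 °C
Reagents that add atoms: tert-butyl hydroperoxide CC(C)(C)OO
Why: Katsuki–Sharpless asymmetric epoxidation is hydroxyl-directed, so only the allylic 2,3-alkene reacts, and L-(+)-tartrate gives the (2S,3S) epoxide whose C3–O bond becomes the C10–O stereocentre.

Step 2
Reactants: 2 (2S,3S)-2,3-epoxygeraniol
Product: 3 (3S)-3,7-dimethyloct-6-ene-1,3-diol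
Conditions: Red-Al, THF, 0 → 23 °C; Rochelle salt work-up
Reagents that add atoms: none
Why: Red-Al reductive opening of a 2,3-epoxy alcohol delivers hydride intramolecularly to C2 (1,3-diol selective), leaving the tertiary C–O bond and its configuration untouched.

Step 3
Reactants: 3 (3S)-3,7-dimethyloct-6-ene-1,3-diol
Product: 4 (3S)-3,7-dimethyl-1,3-bis(triethylsilyloxy)oct-6-ene
Conditions: TESOTf (2.4 equiv), 2,6-lutidine, CH2Cl2, −78 → 0 °C
Reagents that add atoms: triethylsilyl triflate CC[Si](CC)(CC)OS(=O)(=O)C(F)(F)F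
Why: Silyl triflate silylation caps both the primary and the tertiary hydroxyl, which stops the tertiary oxygen from opening the epoxide made next.

Step 4
Reactants: 4 (3S)-3,7-dimethyl-1,3-bis(triethylsilyloxy)oct-6-ene
Product: 5 (3S,6S)-6,7-epoxy-3,7-dimethyl-1,3-bis(triethylsilyloxy)octane
Conditions: ent-Shi ketone (L-fructose-derived, 30 mol%), Oxone, K2CO3, Bu4NHSO4, MeCN–DMM/aq. borate buffer (pH 10.5), 0 °C
Reagents that add atoms: potassium peroxymonosulfate (Oxone) [K+].[O-]S(=O)(=O)OO
Why: Shi asymmetric epoxidation transfers oxygen from the chiral dioxirane to the electron-rich trisubstituted alkene through the spiro transition state, and the L-fructose-derived ketone sets 6S (future C3) under catalyst control.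

Step 5
Reactants: 5 (3S,6S)-6,7-epoxy-3,7-dimethyl-1,3-bis(triethylsilyloxy)octane
Product: 6 (3S,6S)-2,6-dimethyl-3,6,8-tris(triethylsilyloxy)oct-1-ene
Conditions: TESOTf (1.5 equiv), DBU (2 equiv), toluene, 0 → 23 °C
Reagents that add atoms: triethylsilyl triflate CC[Si](CC)(CC)OS(=O)(=O)C(F)(F)F
Why: Noyori-type silyl-triflate/amidine epoxide isomerisation cleaves the silyl-activated tertiary C–O bond and removes a methyl proton, giving the secondary allylic silyl ether with the 1,1-disubstituted alkene while the C–O stereocentre is retained.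

Step 6
Reactants: 6 (3S,6S)-2,6-dimethyl-3,6,8-tris(triethylsilyloxy)oct-1-ene
Product: 8 (3S,6S)-3,7-dimethyl-3,6-bis(triethylsilyloxy)oct-7-enal, via alkoxysulfonium chloride 7 (not isolated)
Conditions: (COCl)2, DMSO, CH2Cl2, −78 → −30 °C; Et3N, −78 → 0 °C
Reagents that add atoms: none
Why: Under Swern conditions a primary triethylsilyl ether is converted directly into the aldehyde while secondary and tertiary triethylsilyl ethers survive.

Step 7
Reactants: 9 sorbyl alcohol [(2E,4E)-hexa-2,4-dien-1-ol]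
Product: 10 (2E,4E)-hexa-2,4-dien-1-yl methyl carbonate
Conditions: ClCO2Me, pyridine, CH2Cl2, 0 °C
Reagents that add atoms: methyl chloroformate COC(Cl)=O
Why: Simple O-acylation of the primary allylic alcohol gives the carbonate leaving group needed for allyl-metal chemistry.

Step 8
Reactants: 10 (2E,4E)-hexa-2,4-dien-1-yl methyl carbonate
Product: 12 (3S,4E)-hexa-1,4-dien-3-ol, via allyl hydrogen carbonate 11 (not isolated)
Conditions: [Ir(cod)Cl]2 (2 mol%), (Sa,Sc,Sc)-binaphthyl bis(1-phenylethyl)phosphoramidite (4 mol%), TBD (cat., activation), KHCO3 (2 equiv), THF–H2O 20:1, 35 °C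
Reagents that add atoms: potassium hydrogencarbonate [K+].OC([O-])=O
Why: Proposed new method: Ir/phosphoramidite-catalysed branched- and enantioselective allylic substitution of a 2,4-dienyl carbonate by an oxygen nucleophile, in which oxidative addition gives a cyclometalated (η3-allyl)Ir(III) complex whose substituted terminus C3 is the most electrophilic, outer-sphere attack of hydrogencarbonate anti to Ir forms the C–O stereocentre as 3S, and the hydrogen carbonate 11 loses CO2 to give the skipped dienol with the distal propenyl group outside the η3 unit; the closest known reaction type is Ir-catalysed branched-selective allylic hydroxylation, etherification and esterification of monosubstituted allyl carbonates together with Ir-catalysed amination and alkylation of dienyl carbonates at C3.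

Step 9
Reactants: 12 (3S,4E)-hexa-1,4-dien-3-ol; 13 2-(bromomethyl)acrylic acid
Product: 15 (3S,4E)-hexa-1,4-dien-3-yl 2-(bromomethyl)prop-2-enoate, via O-acylisourea 14 (not isolated)
Conditions: DIC (1.2 equiv), DMAP (5 mol%), CH2Cl2, −10 → 0 °C
Reagents that add atoms: none
Why: Steglich esterification forms the future lactone C–O ester bond without touching the carbinol stereocentre, and low DMAP loading at low temperature protects the allylic bromide.

Step 10
Reactants: 15 (3S,4E)-hexa-1,4-dien-3-yl 2-(bromomethyl)prop-2-enoate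
Product: 16 (5R)-3-(bromomethyl)-5-[(1E)-prop-1-en-1-yl]furan-2(5H)-one
Conditions: Grubbs II (5 mol%), CH2Cl2 (0.01 M), 40 °C
Reagents that add atoms: none
Why: Ring-closing metathesis, in which the Ru alkylidene forms at the unhindered vinyl group and closes onto the acrylate to give the butenolide while the slower-initiating 1,2-disubstituted propenyl group is kept as the later metathesis handle; the stereocentre is not involved.

Step 11
Reactants: 8 (3S,6S)-3,7-dimethyl-3,6-bis(triethylsilyloxy)oct-7-enal; 16 (5R)-3-(bromomethyl)-5-[(1E)-prop-1-en-1-yl]furan-2(5H)-one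
Product: 18 (4R,5R)-4-[(1S,3S,6S)-1-hydroxy-3,7-dimethyl-3,6-bis(triethylsilyloxy)oct-7-en-1-yl]-3-methylidene-5-[(1E)-prop-1-en-1-yl]oxolan-2-one, via allylzinc bromide 17 (not isolated)
Conditions: Zn dust (3 equiv), 16 (1.5 equiv), THF/sat. aq NH4Cl 3:1, 0 → 23 °C
Reagents that add atoms: none
Why: Zinc Barbier allylation (SE2′) of the bromolactone proceeds through a chair Zimmerman–Traxler transition state on the face anti to the C6 propenyl group, which sets C7 (R) trans to C6 and, because the ring locks the allyl unit E-like, the 7,8-anti (8S) carbinol, and it unveils the α-methylene lactone.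

Step 12
Reactants: 18 (the 8S carbinol)
Product: 20 (1R,3S,6S)-3,7-dimethyl-1-[(2R,3R)-4-methylidene-5-oxo-2-[(1E)-prop-1-en-1-yl]oxolan-3-yl]-3,6-bis(triethylsilyloxy)oct-7-en-1-yl 2-methylpropanoate, via oxyphosphonium isobutyrate 19 (not isolated)
Conditions: PPh3, DIAD (betaine pre-formed at 0 °C), i-PrCO2H, toluene, 0 → 23 °C
Reagents that add atoms: isobutyric acid CC(C)C(O)=O
Why: Mitsunobu esterification displaces the oxyphosphonium group by isobutyrate in an SN2 step, forming the C8–O ester bond with inversion to 8R; the other two oxygens are silylated and cannot compete.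

Step 13
Reactants: 20 (the bis-silyl isobutyrate)
Product: 21 (1R,3S,6S)-3,6-dihydroxy-3,7-dimethyl-1-[(2R,3R)-4-methylidene-5-oxo-2-[(1E)-prop-1-en-1-yl]oxolan-3-yl]oct-7-en-1-yl 2-methylpropanoate
Conditions: HF·pyridine, pyridine, THF, 0 → 23 °C
Reagents that add atoms: none
Why: Buffered fluoride desilylation removes the secondary allylic and the tertiary triethylsilyl ethers without touching the isobutyrate or the α-methylene lactone, and frees the allylic hydroxyl that assists the final metathesis.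

Step 14
Reactants: 21 (the seco-diene diol)
Product: 22 (3S,6R,7R,8R,10S,4Z)-3,10-dihydroxy-8-(2-methylpropanoyloxy)germacra-4,11(13)-dien-12,6-olide (target)
Conditions: Hoveyda–Grubbs II (15 mol%), 1,4-benzoquinone (30 mol%), toluene (1 mM), 80 °C
Reagents that add atoms: none
Why: Ring-closing metathesis, initiated at the propenyl group and closing onto the isopropenyl group next to the free allylic hydroxyl, forms C4=C5 with loss of propene, and the ten-membered ring enforces the Z geometry of the new trisubstituted alkene; no stereocentre is affected.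

**Compound list**

1 | geraniol, (2E)-3,7-dimethylocta-2,6-dien-1-ol | C/C(=C\CO)CCC=C(C)C | starting material
2 | (2S,3S)-2,3-epoxygeraniol, [(2S,3S)-3-methyl-3-(4-methylpent-3-en-1-yl)oxiran-2-yl]methanol | OC[C@@H]1O[C@@]1(C)CCC=C(C)C | intermediate
3 | (3S)-3,7-dimethyloct-6-ene-1,3-diol | OCC[C@@](C)(O)CCC=C(C)C | intermediate
4 | (3S)-3,7-dimethyl-1,3-bis(triethylsilyloxy)oct-6-ene | CC[Si](CC)(CC)OCC[C@@](C)(O[Si](CC)(CC)CC)CCC=C(C)C | intermediate
5 | (3S,6S)-6,7-epoxy-3,7-dimethyl-1,3-bis(triethylsilyloxy)octane | CC[Si](CC)(CC)OCC[C@@](C)(O[Si](CC)(CC)CC)CC[C@@H]1OC1(C)C | intermediate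
6 | (3S,6S)-2,6-dimethyl-3,6,8-tris(triethylsilyloxy)oct-1-ene | CC[Si](CC)(CC)OCC[C@@](C)(O[Si](CC)(CC)CC)CC[C@H](O[Si](CC)(CC)CC)C(C)=C | intermediate
7 | {[(3S,6S)-3,7-dimethyl-3,6-bis(triethylsilyloxy)oct-7-en-1-yl]oxy}dimethylsulfonium chloride | C[S+](C)OCC[C@@](C)(O[Si](CC)(CC)CC)CC[C@H](O[Si](CC)(CC)CC)C(C)=C.[Cl-] | intermediate
8 | (3S,6S)-3,7-dimethyl-3,6-bis(triethylsilyloxy)oct-7-enal | O=CC[C@@](C)(O[Si](CC)(CC)CC)CC[C@H](O[Si](CC)(CC)CC)C(C)=C | intermediate
9 | sorbyl alcohol, (2E,4E)-hexa-2,4-dien-1-ol | C/C=C/C=C/CO | starting material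
10 | (2E,4E)-hexa-2,4-dien-1-yl methyl carbonate | C/C=C/C=C/COC(=O)OC | intermediate
11 | (3S,4E)-hexa-1,4-dien-3-yl hydrogen carbonate | C/C=C/[C@@H](OC(O)=O)C=C | intermediate
12 | (3S,4E)-hexa-1,4-dien-3-ol | C/C=C/[C@@H](O)C=C | intermediate
13 | 2-(bromomethyl)acrylic acid | OC(=O)C(=C)CBr | starting material
14 | O-[2-(bromomethyl)acryloyl]-N,N'-diisopropylisourea | C=C(CBr)C(=O)OC(=NC(C)C)NC(C)C | intermediate
15 | (3S,4E)-hexa-1,4-dien-3-yl 2-(bromomethyl)prop-2-enoate | C/C=C/[C@@H](OC(=O)C(=C)CBr)C=C | intermediate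
16 | (5R)-3-(bromomethyl)-5-[(1E)-prop-1-en-1-yl]furan-2(5H)-one | C/C=C/[C@H]1OC(=O)C(CBr)=C1 | intermediate
17 | {[(5R)-2-oxo-5-[(1E)-prop-1-en-1-yl]-2,5-dihydrofuran-3-yl]methyl}zinc bromide | C/C=C/[C@H]1OC(=O)C(C[Zn]Br)=C1 | intermediate
18 | (4R,5R)-4-[(1S,3S,6S)-1-hydroxy-3,7-dimethyl-3,6-bis(triethylsilyloxy)oct-7-en-1-yl]-3-methylidene-5-[(1E)-prop-1-en-1-yl]oxolan-2-one | C/C=C/[C@H]1OC(=O)C(=C)[C@@H]1[C@@H](O)C[C@@](C)(O[Si](CC)(CC)CC)CC[C@H](O[Si](CC)(CC)CC)C(C)=C | intermediate
19 | oxyphosphonium salt of 18 (C8–O–PPh3+) with isobutyrate counter-ion | C/C=C/[C@H]1OC(=O)C(=C)[C@@H]1[C@@H](O[P+](c1ccccc1)(c1ccccc1)c1ccccc1)C[C@@](C)(O[Si](CC)(CC)CC)CC[C@H](O[Si](CC)(CC)CC)C(C)=C.CC(C)C([O-])=O | intermediate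
20 | (1R,3S,6S)-3,7-dimethyl-1-[(2R,3R)-4-methylidene-5-oxo-2-[(1E)-prop-1-en-1-yl]oxolan-3-yl]-3,6-bis(triethylsilyloxy)oct-7-en-1-yl 2-methylpropanoate | C/C=C/[C@H]1OC(=O)C(=C)[C@@H]1[C@H](OC(=O)C(C)C)C[C@@](C)(O[Si](CC)(CC)CC)CC[C@H](O[Si](CC)(CC)CC)C(C)=C | intermediate
21 | (1R,3S,6S)-3,6-dihydroxy-3,7-dimethyl-1-[(2R,3R)-4-methylidene-5-oxo-2-[(1E)-prop-1-en-1-yl]oxolan-3-yl]oct-7-en-1-yl 2-methylpropanoate | C/C=C/[C@H]1OC(=O)C(=C)[C@@H]1[C@H](OC(=O)C(C)C)C[C@@](C)(O)CC[C@H](O)C(C)=C | intermediate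
22 | (3S,6R,7R,8R,10S,4Z)-3,10-dihydroxy-8-(2-methylpropanoyloxy)germacra-4,11(13)-dien-12,6-olide (3β,10α-dihydroxy-8β-isobutyryloxy, 6α,12-olide) | C=C1C(=O)O[C@@H]2/C=C(/C)[C@@H](O)CC[C@](C)(O)C[C@@H](OC(=O)C(C)C)[C@@H]12 | target

**Step count and risks**

Total steps: 14. Longest linear sequence: 10 (steps 1–6 and 11–14 from geraniol); the butenolide branch is 4 steps (7–10).

Step 8 (proposed new step). The hydrogencarbonate could attack C5 or C1 of the dienyl unit, the skipped dienol could re-ionise, or the ee could be low; any of these would undermine C6 and with it C7 and C8. The fallback uses known chemistry, sets out from 9 and comes back at 12. Sharpless asymmetric epoxidation of 9 (Ti(OiPr)4, D-(−)-DIPT, t-BuOOH) gives [(2R,3R)-3-[(1E)-prop-1-en-1-yl]oxiran-2-yl]methanol F1. Iodination (I2, PPh3, imidazole) gives (2S,3R)-2-(iodomethyl)-3-[(1E)-prop-1-en-1-yl]oxirane F2. Zinc dust in AcOH/EtOH then opens the iodo-epoxide reductively to 12, the epoxide C–O bond becoming the carbinol C–O bond.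

Step 12 (Mitsunobu at C8). The carbinol is flanked by a branched ring carbon, so elimination towards C7 or an incomplete reaction with the weakly acidic isobutyric acid is possible. The fallback sets the 8R configuration in the C–C bond formation instead of by substitution; it sets out from 16 (used with 8) and comes back at 20. Stannylation of 16 (Bu3SnCl, Zn, THF/aq NH4Cl) gives (5R)-5-[(1E)-prop-1-en-1-yl]-3-[(tributylstannyl)methyl]furan-2(5H)-one F3. BF3·OEt2-promoted addition of F3 to 8 at −78 °C goes through an open antiperiplanar transition state (7,8-syn selective) and gives (4R,5R)-4-[(1R,3S,6S)-1-hydroxy-3,7-dimethyl-3,6-bis(triethylsilyloxy)oct-7-en-1-yl]-3-methylidene-5-[(1E)-prop-1-en-1-yl]oxolan-2-one F4. Acylation of F4 with isobutyric anhydride/DMAP (retention) gives 20.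

Step 14 (macrocyclic metathesis). A strained ten-membered ring with a trisubstituted Z alkene must form from a hindered isopropenyl group; oligomers, the E isomer or allylic-alcohol isomerisation may result. The fallback moves ring closure ahead of the C8 inversion and the deprotection, so it runs on a different, less encumbered substrate; it sets out from 18 and comes back at 22. Ring-closing metathesis of 18 (Hoveyda–Grubbs II, toluene, high dilution) gives (3S,6R,7R,8S,10S,4Z)-8-hydroxy-3,10-bis(triethylsilyloxy)germacra-4,11(13)-dien-12,6-olide F5. Mitsunobu esterification with isobutyric acid on the rigid ring gives (3S,6R,7R,8R,10S,4Z)-8-(2-methylpropanoyloxy)-3,10-bis(triethylsilyloxy)germacra-4,11(13)-dien-12,6-olide F6. HF·pyridine then gives 22.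

**Further compounds**

F1 | step 8 | [(2R,3R)-3-[(1E)-prop-1-en-1-yl]oxiran-2-yl]methanol | C/C=C/[C@H]1O[C@@H]1CO
F2 | step 8 | (2S,3R)-2-(iodomethyl)-3-[(1E)-prop-1-en-1-yl]oxirane | C/C=C/[C@H]1O[C@@H]1CI
F3 | step 12 | (5R)-5-[(1E)-prop-1-en-1-yl]-3-[(tributylstannyl)methyl]furan-2(5H)-one | C/C=C/[C@H]1OC(=O)C(C[Sn](CCCC)(CCCC)CCCC)=C1
F4 | step 12 | (4R,5R)-4-[(1R,3S,6S)-1-hydroxy-3,7-dimethyl-3,6-bis(triethylsilyloxy)oct-7-en-1-yl]-3-methylidene-5-[(1E)-prop-1-en-1-yl]oxolan-2-one | C/C=C/[C@H]1OC(=O)C(=C)[C@@H]1[C@H](O)C[C@@](C)(O[Si](CC)(CC)CC)CC[C@H](O[Si](CC)(CC)CC)C(C)=C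
F5 | step 14 | (3S,6R,7R,8S,10S,4Z)-8-hydroxy-3,10-bis(triethylsilyloxy)germacra-4,11(13)-dien-12,6-olide | C=C1C(=O)O[C@@H]2/C=C(/C)[C@@H](O[Si](CC)(CC)CC)CC[C@](C)(O[Si](CC)(CC)CC)C[C@H](O)[C@@H]12
F6 | step 14 | (3S,6R,7R,8R,10S,4Z)-8-(2-methylpropanoyloxy)-3,10-bis(triethylsilyloxy)germacra-4,11(13)-dien-12,6-olide | C=C1C(=O)O[C@@H]2/C=C(/C)[C@@H](O[Si](CC)(CC)CC)CC[C@](C)(O[Si](CC)(CC)CC)C[C@@H](OC(=O)C(C)C)[C@@H]12
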